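(The runs stem from a simulated flask from invented constants.)

The amounts first: starting material runs from 0.080 M to 1.2 M against 1.6 mM of free catalyst, so teal asks 50.0 rounds of each catalyst and amber 750. Before committing to a charge for the next run, I want to know how many rounds one catalyst lasts.

| setting | Sunday's | teal | violet | red | grey | amber |
|---|---|---|---|---|---|---|
| starting material | 0.080 M | 0.080 M | 0.15 M | 0.30 M | 0.60 M | 1.2 M |
| free catalyst | 1.1 mM | 1.6 mM | 1.6 mM | 1.6 mM | 1.6 mM | 1.6 mM |
| remark | run made earlier |  |  |  |  |  |
| time |  | 30 min | 30 min | 30 min | 30 min | 30 min |

Sunday's run (percent of the starting material charged)

| time / min | product / % |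
|---|---|
| 0.500 | 2.2 |
| 0.833 | 3.8 |
| 1.33 | 6.5 |
| 2.00 | 8.5 |
| 4.00 | 14.5 |
| 6.00 | 20.3 |

(readings scatter by 1 percentage point)

- a reading or a percentage of product counts all its forms, free or not
- the concentration of product that is asked is that of its free form alone
- "hardly changes" means that all values lie within two and a half points (for a concentration: within two and a half percent of the largest)
- no earlier run changes the charge of free catalyst; that part of a forecast is a guess

* [product] (only what is free in solution) at the end for teal, violet, red, grey, amber, in this order
* how the row runs (rises all the way / falls all the way / falls, then rises / hardly changes / rises, then falls)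

I follow one catalyst: at each round it either comes back or is lost. Sunday's run shows how often, if its sag is catalyst lost. Over the first 2.00 min, product forms at 0.0444 min⁻¹ per unit of starting material left, and between 4.00 min and 6.00 min at 0.0351 min⁻¹. So a fraction 0.791 of the activity reads as remaining. Between those two stretches, I then estimate that Sunday's run loses 0.230 mM of catalyst while making 10.5 mM of product. That gives 45.8 for N, the turnover number, defined here as product made per catalyst lost. A catalyst's chance of being lost at each round is then one in N.

By this reckoning, which is mine, 1.6 mM of catalyst makes about 0.0732 M of product, far less than amber's charge. I expect the row to climb to about that value and then hardly change, so for the next run I keep the charge near violet's 0.15 M and treat the higher flasks as a test of this ceiling. N is rough: the late rate is a difference of two readings, each with a scatter of 1 percentage point.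

The forecast reads the same sag differently: “I read the sag as mild product inhibition”. It gives 0.054 M for teal, and for amber 0.41 M, a value more than my ceiling, and its row rises all the way.

The flasks give 0.0601 M, 0.0889 M, 0.0960 M, 0.0816 M and 0.0666 M, so the row rises, then falls, turning near 0.24 M of starting material.

    2 catalyst intermediate → spent catalyst (k = 2900 M⁻¹ min⁻¹)
    crystals ⇌ product, rate k2*(cs2 - [product]) while solid is left; crystals form when [product] > cs2 (solubility = 0.120 M, k = 9.80 min⁻¹)
    starting material + free catalyst → catalyst intermediate (k = 38.0 M⁻¹ min⁻¹)
    catalyst intermediate → free catalyst + product (k = 45.0 min⁻¹)

At 30.0 min, 98.5% of amber's catalyst is spent catalyst, with 94.3% of its starting material still there. Counted from the start as product per catalyst lost, amber gives 42.2 against the 45.8 read from a stretch of Sunday's run, and teal, with 26.5% of its catalyst spent, gives 142.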